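**Retrosynthetic overview**
- Last bonds: the C11–O aryl ether (Mitsunobu with umbelliferone), C8=C12 (carbonyl methylenation) and C9–C11 (α-methylenation, then conjugate borylation), all from the Δ6-8-ketone 17.
- Ring A (C1–C5, C10) is traced back to the five-membered ring (C1, C2, C3, C5, C10) of hydrindenol 11: C4 with both methyl groups is inserted between C3 and C5 by a one-carbon ring enlargement.
- Enabling feature: in ring A the oxygen-bearing C3 is flanked by the quaternary gem-dimethyl C4, which is bonded to ring-fusion C5. This C3(O)–C4(CH3)2–C5 array is the retron of a semipinacol shift of C5 from a C3 carbinol to an isopropenyl-derived C4. C5 is kept alkenyl (C5=C6) so that it is the migrating carbon and the trans fusion can be set afterwards.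
- Ring order: ring B (from cyclohexanone ketal 1, C10 set by a chiral-imine Michael addition) → five-membered ring by reductive ketone–nitrile coupling → ring A by enlargement → C5–H by hydroboration → diene and ether.

Key step: step 5

Assumption: ketone 1 is taken as a catalogue compound; locants C1–C12 in the text are drimane locants (ring A = C1–C5 and C10; ring B = C5–C10; C11 = oxygenated CH2 on C9; C12 = CH2 on C8).

**Route**

Step 1
Reactants: 1 7-methyl-1,4-dioxaspiro[4.5]decan-8-one (racemic); 2 (R)-1-phenylethylamine; 3 acrylonitrile
Product: 6 3-[(7R)-7-methyl-8-oxo-1,4-dioxaspiro[4.5]decan-7-yl]propanenitrile, via ketimine 4 (not isolated), via adduct ketimine 5 (not isolated)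
Conditions: 2, TsOH (cat.), toluene, reflux with azeotropic removal of water; then 3, THF, 50 °C; then 20% aq. AcOH, rt
Reagents that add atoms: acrylonitrile (C=CC#N); water (O)
Why: Michael addition of the more substituted secondary-enamine tautomer of a chiral imine (deracemising α-alkylation) through a compact chair-like transition state with internal N–H transfer, in which the auxiliary shields one enamine face so that the quaternary C10 should form in the (R) configuration (the (R)-amine is chosen by analogy with the established sense for 2-methylcyclohexanone), and mild acid then hydrolyses the imine without touching the ketal.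

Step 2
Reactants: 6 3-[(7R)-7-methyl-8-oxo-1,4-dioxaspiro[4.5]decan-7-yl]propanenitrile
Product: 8 (3aR)-7a-hydroxy-3a-methyloctahydroindene-1,5-dione 5-ethylene ketal (either C7a epimer), via hydroxy ketimine 7 (not isolated)
Conditions: Cp2TiCl2 (C10H10Cl2Ti, 10 mol%), Zn, Me3SiCl, Et3N·HCl, THF, rt; then aq. citric acid
Reagents that add atoms: water (O)
Why: Titanocene-catalysed reductive ketone–nitrile coupling, in which trivalent titanium formed by zinc gives a ketyl-type species that closes the five-membered ring between the ketone carbon (C5) and the nitrile carbon (C3) and the imine is hydrolysed on work-up; the new carbinol centre is not controlled because it is removed in step 3.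

Step 3
Reactants: 8 (3aR)-7a-hydroxy-3a-methyloctahydroindene-1,5-dione 5-ethylene ketal
Product: 9 (3aR)-3a-methyl-2,3,3a,4,5,6-hexahydroinden-1-one 5-ethylene ketal with a C7=C7a double bond
Conditions: SOCl2, pyridine, CH2Cl2, 0 °C
Reagents that add atoms: none
Why: Dehydration of a tertiary α-ketol through its chlorosulfite (E2 with pyridine), where the only β-hydrogens sit on the ring B methylene (C6) because C10 is quaternary, so only the conjugated enone can form.

Step 4
Reactants: 9 (3aR)-3a-methyl-2,3,3a,4,5,6-hexahydroinden-1-one 5-ethylene ketal with a C7=C7a double bond; 10 isopropenylmagnesium bromide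
Product: 11 (3aR)-1-isopropenyl-3a-methyl-1,2,3,3a,4,6-hexahydroinden-1-ol 5-ethylene ketal (both C1 epimers)
Conditions: CeCl3, THF, −78 °C to 0 °C; aq. NH4Cl; chromatography on Et3N-buffered silica
Reagents that add atoms: isopropenylmagnesium bromide (C=C(C)[Mg]Br)
Why: 1,2-Addition of an organocerium reagent to an enone, cerium suppressing conjugate addition and enolisation; the configuration of the new carbinol carbon is irrelevant because it becomes the C3 carbonyl carbon in step 5.

Step 5
Reactants: 11 (3aR)-1-isopropenyl-3a-methyl-1,2,3,3a,4,6-hexahydroinden-1-ol 5-ethylene ketal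
Product: 12 8,8-ethylenedioxy-11,12-dinordrim-5-en-3-one
Conditions: [N,N'-bis(3,5-di-tert-butylsalicylidene)-1,2-cyclohexanediaminato]cobalt (C36H52CoN2O2, divalent cobalt, 5 mol%), N-fluoro-2,4,6-trimethylpyridinium tetrafluoroborate, PhSiH3, acetone, 0 °C to rt
Reagents that add atoms: none
Why: Hydrogen-atom-transfer radical–polar crossover semipinacol rearrangement (closest known type: cobalt–salen/N-fluoropyridinium/silane isomerisation of tertiary allylic alcohols to ring-enlarged ketones): a cobalt hydride delivers a hydrogen atom to the CH2 terminus of the 1,1-disubstituted isopropenyl group, the tertiary C4 radical is oxidised through an alkylcobalt species to a cation equivalent, and the alkenyl carbon C5 shifts from the carbinol carbon C3 to C4 while the hydroxyl becomes the C3 carbonyl. This 1,2-shift enlarges the five-membered ring (C1, C2, C3, C5, C10) to six-membered ring A by inserting C4, so the ring closes by migration and not by cyclisation, and the same event forms the quaternary gem-dimethyl C4 and the congested C4–C5 bond. No stereocentre is created: C10 is untouched, the carbinol centre is destroyed, and C5 stays sp2 so that the ring fusion can be set from the decalin in step 7. The selectivity needed is migration of C5 and not of C2, and the C5=C6 π-bond secures it, because an alkenyl group bridges to the electron-poor C4 and migrates far faster than a primary alkyl carbon; a radical 1,2-vinyl shift through a cyclopropylcarbinyl radical followed by oxidation of the ketyl leads to the same product. Chemoselectivity rests on hydrogen-atom transfer being much faster to the 1,1-disubstituted alkene than to the trisubstituted ring alkene, and the near-neutral conditions should spare the ketal and avoid ionisation of the doubly allylic alcohol.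

Step 6
Reactants: 12 8,8-ethylenedioxy-11,12-dinordrim-5-en-3-one
Product: 13 8,8-ethylenedioxy-11,12-dinordrim-5-en-3β-ol
Conditions: NaBH4, MeOH/THF, 0 °C
Reagents that add atoms: none
Why: Borohydride reduction of a 4,4-dimethyl-3-ketone, with hydride delivered axially from the α-face because the β-face is blocked by the axial methyl groups on C4 and C10, giving the equatorial 3β-alcohol.

Step 7
Reactants: 13 8,8-ethylenedioxy-11,12-dinordrim-5-en-3β-ol
Product: 15 8,8-ethylenedioxy-11,12-dinor-5α-drimane-3β,6α-diol, via 6α-alkylborane 14 (not isolated)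
Conditions: BH3·THF (excess), THF, 0 °C to rt; then NaOH, H2O2, 0 °C
Reagents that add atoms: hydrogen peroxide (OO)
Why: Brown hydroboration–oxidation, in which syn addition of B–H to the trisubstituted C5=C6 from the α-face (opposite the C10 and 4β methyl groups), with boron on the less substituted C6, sets the 5α-hydrogen and hence the trans ring fusion, and leaves a 6α-hydroxyl that serves only as a leaving group in step 8.

Step 8
Reactants: 15 8,8-ethylenedioxy-11,12-dinor-5α-drimane-3β,6α-diol
Product: 17 3β-hydroxy-11,12-dinor-5α-drim-6-en-8-one, via dihydroxy ketone 16 (not isolated)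
Conditions: 2 M HCl, THF, 45 °C
Reagents that add atoms: water (O)
Why: Acidic ketal hydrolysis followed by acid-catalysed β-elimination of the resulting β-hydroxy ketone, which can only place the double bond at C6=C7 because C7 is the single carbon between carbinol and carbonyl, while the non-activated 3β-hydroxyl stays.

Step 9
Reactants: 17 3β-hydroxy-11,12-dinor-5α-drim-6-en-8-one; 18 paraformaldehyde
Product: 20 3β-hydroxy-12-nor-5α-drima-6,9(11)-dien-8-one, via Mannich base 19 (not isolated)
Conditions: N-methylanilinium trifluoroacetate, THF, reflux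
Reagents that add atoms: formaldehyde (C=O)
Why: Mannich condensation–elimination (α-methylenation) at C9, the only enolisable α-carbon of the enone, under mildly acidic conditions that tolerate the free 3β-hydroxyl; no stereocentre is formed.

Step 10
Reactants: 20 3β-hydroxy-12-nor-5α-drima-6,9(11)-dien-8-one
Product: 22 3β,11-dihydroxy-12-nor-5α,9α-drim-6-en-8-one, via 11-boryl ketone 21 (not isolated)
Conditions: B2pin2 (1.1 equiv), CuCl (5 mol%), DPEphos, NaOt-Bu (10 mol%), MeOH (2 equiv), THF, rt; then NaBO3·4H2O, THF/H2O, rt
Reagents that add atoms: sodium perborate ([Na+].[O-]OB(O)O)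
Why: Copper-catalysed conjugate borylation (1,4-addition of a boryl–monovalent copper species) at the unhindered exocyclic methylene in preference to the β-substituted ring enone, then C–B oxidation with retention; protonation of the enolate at C9 from the α-face, anti to the axial C10 methyl, places C11 β (equatorial), which is also the thermodynamic epimer of this enolisable centre.

Step 11
Reactants: 22 3β,11-dihydroxy-12-nor-5α,9α-drim-6-en-8-one; 23 dibromomethane
Product: 24 5α,9α-drima-6,8(12)-diene-3β,11-diol
Conditions: Zn, CH2Br2, TiCl4, THF/CH2Cl2, 0 °C to rt; NaHCO3 quench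
Reagents that add atoms: dibromomethane (BrCBr)
Why: Lombardo methylenation, whose non-basic zinc/titanium methylene reagent converts the enone carbonyl into the exocyclic C8=C12 without enolising C9 or provoking retro-aldol loss of C11, and tolerates free hydroxyl groups when used in excess.

Step 12
Reactants: 24 5α,9α-drima-6,8(12)-diene-3β,11-diol; 25 umbelliferone (7-hydroxycoumarin)
Product: 26 7-[(3β-hydroxy-5α,9α-drima-6,8(12)-dien-11-yl)oxy]coumarin (target)
Conditions: PPh3, DIAD, THF, 0 °C to rt
Reagents that add atoms: umbelliferone (Oc1ccc2ccc(=O)oc2c1)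
Why: Mitsunobu etherification, in which the acidic phenol (pKa about 8) displaces the oxyphosphonium of the primary C11 alcohol while the equatorial 3β-hydroxyl next to the gem-dimethyl carbon is far too hindered to compete; no stereocentre is involved.

**Compound list**

1 | 7-methyl-1,4-dioxaspiro[4.5]decan-8-one (racemic) | CC1CC2(OCCO2)CCC1=O | starting material
2 | (R)-1-phenylethylamine | C[C@@H](N)c1ccccc1 | starting material
3 | acrylonitrile | C=CC#N | starting material
4 | N-[(1R)-1-phenylethyl] ketimine of 1 (imine isomers, α-methyl centre mobile) | CC1CC2(OCCO2)CCC1=N[C@H](C)c1ccccc1 | intermediate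
5 | Michael-adduct ketimine, (R) at the new quaternary carbon | N#CCC[C@]1(C)CC2(OCCO2)CCC1=N[C@H](C)c1ccccc1 | intermediate
6 | 3-[(7R)-7-methyl-8-oxo-1,4-dioxaspiro[4.5]decan-7-yl]propanenitrile | N#CCC[C@]1(C)CC2(OCCO2)CCC1=O | intermediate
7 | (3aR)-7a-hydroxy-1-imino-3a-methyloctahydroinden-5-one ethylene ketal (either C7a epimer) | N=C1CC[C@]2(C)CC3(OCCO3)CCC12O | intermediate
8 | (3aR)-7a-hydroxy-3a-methyloctahydroindene-1,5-dione 5-ethylene ketal (either C7a epimer) | O=C1CC[C@]2(C)CC3(OCCO3)CCC12O | intermediate
9 | (3aR)-3a-methyl-2,3,3a,4,5,6-hexahydroinden-1-one 5-ethylene ketal, C7=C7a conjugated to the ketone | O=C1CC[C@]2(C)CC3(OCCO3)CC=C12 | intermediate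
10 | isopropenylmagnesium bromide | C=C(C)[Mg]Br | starting material
11 | (3aR)-1-isopropenyl-3a-methyl-1,2,3,3a,4,6-hexahydroinden-1-ol 5-ethylene ketal, C7=C7a (both C1 epimers) | C=C(C)C1(O)CC[C@]2(C)CC3(OCCO3)CC=C12 | intermediate
12 | 8,8-ethylenedioxy-11,12-dinordrim-5-en-3-one (10β-methyl, 4,4-dimethyl) | O1CCOC12CC=C3C(C)(C)C(=O)CC[C@]3(C)C2 | intermediate
13 | 8,8-ethylenedioxy-11,12-dinordrim-5-en-3β-ol | O1CCOC12CC=C3C(C)(C)[C@@H](O)CC[C@]3(C)C2 | intermediate
14 | 6α-boryl-8,8-ethylenedioxy-11,12-dinor-5α-drimane-3β-ol (drawn as the monoalkylborane) | O1CCOC12C[C@H](B)[C@H]3C(C)(C)[C@@H](O)CC[C@]3(C)C2 | intermediate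
15 | 8,8-ethylenedioxy-11,12-dinor-5α-drimane-3β,6α-diol | O1CCOC12C[C@H](O)[C@H]3C(C)(C)[C@@H](O)CC[C@]3(C)C2 | intermediate
16 | 3β,6α-dihydroxy-11,12-dinor-5α-drimane-8-one | O=C1C[C@H](O)[C@H]2C(C)(C)[C@@H](O)CC[C@]2(C)C1 | intermediate
17 | 3β-hydroxy-11,12-dinor-5α-drim-6-en-8-one | O=C1C=C[C@H]2C(C)(C)[C@@H](O)CC[C@]2(C)C1 | intermediate
18 | paraformaldehyde (as formaldehyde) | C=O | starting material
19 | 9-[(N-methylanilino)methyl]-3β-hydroxy-11,12-dinor-5α-drim-6-en-8-one (C9 epimers) | O=C1C=C[C@H]2C(C)(C)[C@@H](O)CC[C@]2(C)C1CN(C)c1ccccc1 | intermediate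
20 | 3β-hydroxy-12-nor-5α-drima-6,9(11)-dien-8-one | O=C1C=C[C@H]2C(C)(C)[C@@H](O)CC[C@]2(C)C1=C | intermediate
21 | 3β-hydroxy-11-(pinacolatoboryl)-12-nor-5α,9α-drim-6-en-8-one | O=C1C=C[C@H]2C(C)(C)[C@@H](O)CC[C@]2(C)[C@H]1CB1OC(C)(C)C(C)(C)O1 | intermediate
22 | 3β,11-dihydroxy-12-nor-5α,9α-drim-6-en-8-one | O=C1C=C[C@H]2C(C)(C)[C@@H](O)CC[C@]2(C)[C@H]1CO | intermediate
23 | dibromomethane | BrCBr | starting material
24 | 5α,9α-drima-6,8(12)-diene-3β,11-diol | C=C1C=C[C@H]2C(C)(C)[C@@H](O)CC[C@]2(C)[C@H]1CO | intermediate
25 | umbelliferone (7-hydroxycoumarin) | Oc1ccc2ccc(=O)oc2c1 | starting material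
26 | 7-[(3β-hydroxy-5α,9α-drima-6,8(12)-dien-11-yl)oxy]coumarin | C=C1C=C[C@H]2C(C)(C)[C@@H](O)CC[C@]2(C)[C@H]1COc1ccc2ccc(=O)oc2c1 | target

**Step count and risks**

Total step count: 12. Longest linear sequence: 12 steps (1 to 26).

Steps most likely to fail:

1. Step 5. The cation equivalent at C4 may be captured by the neighbouring hydroxyl (oxirane closure) or lose a proton back to an alkene, hydrogen-atom transfer may also reach the ring alkene, and the doubly allylic alcohol may ionise on the pyridinium by-product. The fallback sets out from 9 and returns at 12. Enone 9 is treated with 2-lithio-2-(methylselanyl)propane (from 2,2-bis(methylselanyl)propane and n-BuLi, THF, −78 °C) to give the β-hydroxy selenide F1. Soft activation of selenium (AgBF4 on alumina, CH2Cl2, −20 °C) then ionises the C–Se bond, and the same alkenyl 1,2-shift (selenium-triggered semipinacol ring enlargement) should give 12 without any hydrogen-atom-transfer chemistry.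

2. Step 2. Ketyl formation at the hindered α-quaternary ketone may be slow, so that simple reduction of the ketone or partial loss of the ketal under chlorosilane and acid takes over. The fallback sets out from 6 and returns at 9, bypassing 8. Ketone 6 is converted into the hydrazone F2 (N2H4·H2O, EtOH, reflux) and this is iodinated (I2, tetramethylguanidine, Et2O) to the vinyl iodide F3, in which the double bond can only lie toward C6. Iodine–lithium exchange (t-BuLi, THF, −78 °C) and 5-exo attack of the vinyllithium on the nitrile (Parham-type cyclisation) give the conjugated ketimine F4, which mild acidic work-up hydrolyses to enone 9.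

3. Step 12. Displacement at the β-branched primary oxyphosphonium centre may be slow, letting elimination toward C9 or alkylation of the hydrazide anion compete. The fallback sets out from 20 and returns at 26. Base-mediated oxa-Michael addition of 25 to the exocyclic enone of 20 (K2CO3, MeCN, 40 °C) gives the β-aryloxy ketone F5, with C9 set by α-face protonation and equilibration to the equatorial epimer. Lombardo methylenation of F5 (Zn, CH2Br2, TiCl4, 0 °C) then gives 26 directly.

Further compounds
F1 | step 5 | (3aR)-1-[2-(methylselanyl)propan-2-yl]-3a-methyl-1,2,3,3a,4,6-hexahydroinden-1-ol 5-ethylene ketal, C7=C7a (both C1 epimers) | C[Se]C(C)(C)C1(O)CC[C@]2(C)CC3(OCCO3)CC=C12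
F2 | step 2 | hydrazone of 6 | N#CCC[C@]1(C)CC2(OCCO2)CCC1=NN
F3 | step 2 | 3-[(7R)-8-iodo-7-methyl-1,4-dioxaspiro[4.5]dec-8-en-7-yl]propanenitrile | N#CCC[C@]1(C)CC2(OCCO2)CC=C1I
F4 | step 2 | (3aR)-1-imino-3a-methyl-2,3,3a,4,5,6-hexahydroindene 5-ethylene ketal, C7=C7a | N=C1CC[C@]2(C)CC3(OCCO3)CC=C12
F5 | step 12 | 7-[(3β-hydroxy-8-oxo-12-nor-5α,9α-drim-6-en-11-yl)oxy]coumarin | O=C1C=C[C@H]2C(C)(C)[C@@H](O)CC[C@]2(C)[C@H]1COc1ccc2ccc(=O)oc2c1
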